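**Retrosynthetic overview**

1. The target is a (2S,4S)-4′,7-dihydroxyflavan (rings A, B, C; 2,4-cis) joined from C4 to C6 of (2R,3R)-epiafzelechin (rings D, E, F). The last two steps remove one pivalate, two benzyl and two 4-methylbenzyl groups.
2. Key disconnection: C4–C4a of ring F, closed by attack of ring D on the CH2 of a terminal epoxide in aryl ether 17. The strategy rests on ring D: C8a, which carries the ring oxygen O1, is para to C6, which carries the upper flavan-4-yl group. In 17 the two carbons ortho to the ether oxygen (future C4a and C8) are therefore equivalent, and either closure gives the 4→6 linkage.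
3. The O1–C2 bond of ring F comes from Mitsunobu inversion of erythro epoxy alcohol 16 (Sharpless kinetic resolution; ring E from 4-hydroxybenzaldehyde) with the symmetric phenol 12.
4. Phenol 12: the C4(ring C)–aryl(ring D) bond comes from addition of a regiodefined aryl-cerium reagent (ring D from 2-bromoresorcinol) to di-O-benzyl-(2S)-liquiritigenin. Ionic hydrogenation then sets the 2,4-cis relationship by hydride delivery.
5. Ring order: A, B and C are bought with liquiritigenin, D and E are benzene building blocks, and F is the only ring formed, in step 12.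

Key step: step 12

Assumption: commercial (2S)-liquiritigenin is taken as enantiomerically pure; if it is not, 2 is brought to full purity by crystallisation before step 5.

**Step 1**
Reactants: 1 (2S)-liquiritigenin
Product: 2 (2S)-7-benzyloxy-2-(4-benzyloxyphenyl)chroman-4-one
Conditions: BnOH, PPh3, DIAD, THF, 0 °C to rt
Reagents that add atoms: benzyl alcohol, OCc1ccccc1
Why: Mitsunobu O-alkylation of both phenols under essentially neutral conditions avoids the base-induced ring opening to the chalcone that would racemise C2.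

**Step 2**
Reactants: 3 2-bromoresorcinol
Product: 4 2-bromo-1,3-bis(4-methylbenzyloxy)benzene
Conditions: 4-methylbenzyl bromide, K2CO3, DMF, rt
Reagents that add atoms: 4-methylbenzyl bromide, Cc1ccc(CBr)cc1
Why: Williamson etherification; 4-methylbenzyl ethers are hydrogenolysed like benzyl ethers, but every aryl C–H of these groups is ortho to a substituent, which keeps them out of the borylation in step 3.

**Step 3**
Reactants: 4 2-bromo-1,3-bis(4-methylbenzyloxy)benzene
Product: 6 4-bromo-3,5-bis(4-methylbenzyloxy)phenol, via pinacol boronate 5 (not isolated)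
Conditions: B2pin2, [Ir(OMe)(cod)]2 (cat.), 4,4′-di-tert-butyl-2,2′-bipyridine (cat.), THF, 80 °C; then H2O2, NaOH, THF/H2O, 0 °C
Reagents that add atoms: bis(pinacolato)diboron, CC1(C)OB(OC1(C)C)B1OC(C)(C)C(C)(C)O1 (boron of 5); hydrogen peroxide, OO (phenol oxygen of 6)
Why: Iridium-catalysed aromatic C–H borylation is governed by sterics and should take place only at C5, the one C–H with no ortho substituent, with the C–Br bond tolerated; oxidation of the C–B bond then places the hydroxyl para to bromine, which fixes the substitution pattern of ring D.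

**Step 4**
Reactants: 6 4-bromo-3,5-bis(4-methylbenzyloxy)phenol
Product: 7 [4-bromo-3,5-bis(4-methylbenzyloxy)phenoxy]triisopropylsilane
Conditions: i-Pr3SiCl, imidazole, DMF, rt
Reagents that add atoms: triisopropylsilyl chloride, CC(C)[Si](Cl)(C(C)C)C(C)C
Why: Silylation of the phenol; the bulky silyl ether withstands bromine–lithium exchange and the acid of step 6 and is removed selectively by fluoride in step 7.

**Step 5**
Reactants: 7 [4-bromo-3,5-bis(4-methylbenzyloxy)phenoxy]triisopropylsilane; 2 (2S)-7-benzyloxy-2-(4-benzyloxyphenyl)chroman-4-one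
Product: 10 (2S)-7-benzyloxy-2-(4-benzyloxyphenyl)-4-[2,6-bis(4-methylbenzyloxy)-4-(triisopropylsilyloxy)phenyl]chroman-4-ol (mixture of C4 epimers), via aryllithium 8 (not isolated), via arylcerium dichloride 9 (not isolated)
Conditions: 7, n-BuLi, THF, −78 °C; CeCl3, THF, −78 °C; then 2, −78 to −30 °C; aq. NH4Cl; crude carbinol used directly
Reagents that add atoms: n-butyllithium, [Li]CCCC (lithium of 8); cerium trichloride, Cl[Ce](Cl)Cl (cerium and chlorine of 9)
Why: Bromine–lithium exchange at low temperature (faster than benzylic deprotonation) and transmetallation give a weakly basic organocerium reagent that adds to the enolisable ketone instead of deprotonating it, so ring C stays closed and C2 stays S; the configuration of the new carbinol carbon is irrelevant because C4 becomes planar in step 6.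

**Step 6**
Reactants: 10 (2S)-7-benzyloxy-2-(4-benzyloxyphenyl)-4-[2,6-bis(4-methylbenzyloxy)-4-(triisopropylsilyloxy)phenyl]chroman-4-ol
Product: 11 (2S,4S)-7-benzyloxy-2-(4-benzyloxyphenyl)-4-[2,6-bis(4-methylbenzyloxy)-4-(triisopropylsilyloxy)phenyl]chromane (2,4-cis)
Conditions: Et3SiH, CF3CO2H, CH2Cl2, −78 to −20 °C
Reagents that add atoms: none
Why: Ionic hydrogenation: CF3CO2H ionises the tertiary doubly benzylic alcohol to a 4-aryl-chroman-4-ylium ion (stabilised by O1, the 7-benzyloxy group and the trialkoxyphenyl ring), and Et3SiH should deliver hydride pseudo-axially on the face that carries the axial H at C2, that is trans to the equatorial C2 aryl group, so that the C4 aryl group ends equatorial and cis to the C2 aryl group (4S), while C2 is not touched.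

**Step 7**
Reactants: 11 (2S,4S)-7-benzyloxy-2-(4-benzyloxyphenyl)-4-[2,6-bis(4-methylbenzyloxy)-4-(triisopropylsilyloxy)phenyl]chromane
Product: 12 4-[(2S,4S)-7-benzyloxy-2-(4-benzyloxyphenyl)chroman-4-yl]-3,5-bis(4-methylbenzyloxy)phenol
Conditions: Bu4NF, AcOH, THF, 0 °C
Reagents that add atoms: none
Why: Fluoride cleaves the aryl silyl ether selectively, and the acetic acid buffer keeps the electron-rich phenol protonated; the result is the symmetric phenol whose hydroxyl is para to the flavanyl group.

**Step 8**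
Reactants: 13 4-hydroxybenzaldehyde
Product: 14 4-formylphenyl pivalate
Conditions: t-BuCOCl, Et3N, DMAP (cat.), CH2Cl2, 0 °C to rt
Reagents that add atoms: pivaloyl chloride, CC(C)(C)C(Cl)=O
Why: Acylation of the phenol; the hindered ester survives the Grignard, titanium and Mitsunobu steps and turns the 4-oxygen of ring E into a non-donating group.

**Step 9**
Reactants: 14 4-formylphenyl pivalate
Product: 15 rac-4-(1-hydroxyprop-2-en-1-yl)phenyl pivalate
Conditions: CH2=CHMgBr, THF, −78 °C
Reagents that add atoms: vinylmagnesium bromide, C=C[Mg]Br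
Why: Grignard 1,2-addition to the aldehyde, which at low temperature is far more electrophilic than the hindered pivalate; the racemate is resolved in step 10.

**Step 10**
Reactants: 15 rac-4-(1-hydroxyprop-2-en-1-yl)phenyl pivalate
Product: 16 4-[(S)-hydroxy[(2R)-oxiran-2-yl]methyl]phenyl pivalate (erythro)
Conditions: Ti(OiPr)4 (15 mol %), L-(+)-diisopropyl tartrate (20 mol %), t-BuOOH (0.55 equiv), 4 Å molecular sieves, CH2Cl2, −20 °C, stopped near half conversion
Reagents that add atoms: tert-butyl hydroperoxide, CC(C)(C)OO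
Why: Sharpless kinetic resolution: with the L-(+)-tartrate complex the (R)-enantiomer of 15 is epoxidised fast and on the face that gives the erythro epoxy alcohol, so the chiral titanium–tartrate catalyst sets the oxirane carbon (R) and selects the carbinol configuration (named S in 16 only because the oxirane carbon outranks the aryl group), while the slow (S)-enantiomer of 15 is left and separated.

**Step 11**
Reactants: 12 4-[(2S,4S)-7-benzyloxy-2-(4-benzyloxyphenyl)chroman-4-yl]-3,5-bis(4-methylbenzyloxy)phenol; 16 4-[(S)-hydroxy[(2R)-oxiran-2-yl]methyl]phenyl pivalate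
Product: 17 4-[(R)-{4-[(2S,4S)-7-benzyloxy-2-(4-benzyloxyphenyl)chroman-4-yl]-3,5-bis(4-methylbenzyloxy)phenoxy}[(2R)-oxiran-2-yl]methyl]phenyl pivalate (threo)
Conditions: PPh3, DIAD, toluene, 0 °C to rt
Reagents that add atoms: none
Why: Mitsunobu etherification: the phenol displaces the activated benzylic hydroxyl by SN2 with inversion (S to R), turning the erythro alcohol into the threo aryl ether; the non-donating pivaloyloxyphenyl group suppresses ionisation, and the oxirane is not touched.

**Step 12**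
Reactants: 17 threo aryl ether (as named in step 11)
Product: 18 4-[(2R,3R)-6-[(2S,4S)-7-benzyloxy-2-(4-benzyloxyphenyl)chroman-4-yl]-3-hydroxy-5,7-bis(4-methylbenzyloxy)chroman-2-yl]phenyl pivalate
Conditions: AuCl3 (5 mol %), AgOSO2CF3 (15 mol %), CH2Cl2, 0 °C to rt
Reagents that add atoms: none
Why: The cationic gold Lewis acid binds the oxirane oxygen, ring D (activated by three alkoxy groups) attacks the terminal CH2 from the backside in a Friedel–Crafts alkylation, and loss of the arenium proton leaves the C3 oxygen as the free hydroxyl. The closest known reaction type is the gold- or Lewis-acid-catalysed cycloalkylation of aryl 2,3-epoxypropyl ethers to chroman-3-ols. Ring F closes in the 6-endo mode at the epoxide. No stereocentre is formed: C2 (from the Mitsunobu inversion) and C3 (the oxirane CH from the kinetic resolution) keep their configuration because only the CH2–O bond breaks, so the threo ether should give the 2,3-cis (2R,3R) chromanol. The step needs 6-endo over 5-exo opening, which the unhindered primary carbon and the inductively deactivated internal carbon secure, and it needs the benzylic C–O bond at C2 to stay intact, which the non-donating pivaloyloxy group on ring E secures. Regiochemistry on ring D is not an issue, because the ether oxygen is para to the flavanyl-bearing carbon and both ortho carbons give the same 4→6 product.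

**Step 13**
Reactants: 18 (as named in step 12)
Product: 19 (2R,3R)-6-[(2S,4S)-7-benzyloxy-2-(4-benzyloxyphenyl)chroman-4-yl]-2-(4-hydroxyphenyl)-5,7-bis(4-methylbenzyloxy)chroman-3-ol
Conditions: i-Bu2AlH, CH2Cl2, −78 °C; aq. Rochelle salt
Reagents that add atoms: none
Why: Reductive cleavage of the aryl pivalate at low temperature frees the 4′-hydroxyl of ring E without a free phenoxide at room temperature, which could epimerise C2 of ring F by quinone-methide ring opening; the benzylic ethers are inert.

**Step 14**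
Reactants: 19 (as named in step 13)
Product: 20 (2R,3R)-6-[(2S,4S)-7-hydroxy-2-(4-hydroxyphenyl)chroman-4-yl]-2-(4-hydroxyphenyl)chromane-3,5,7-triol (target)
Conditions: H2 (1 atm), Pd(OH)2/C, THF/MeOH, rt
Reagents that add atoms: none
Why: Hydrogenolysis removes the two benzyl and two 4-methylbenzyl ethers under neutral conditions at which the cyclic benzylic C2–O1 bonds of both chroman rings and all four stereocentres should be stable.

**Compound list**

1 | (2S)-liquiritigenin | Oc1ccc([C@@H]2CC(=O)c3ccc(O)cc3O2)cc1 | starting material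
2 | (2S)-7-benzyloxy-2-(4-benzyloxyphenyl)chroman-4-one | c1ccccc1COc1ccc([C@@H]2CC(=O)c3ccc(OCc4ccccc4)cc3O2)cc1 | intermediate
3 | 2-bromoresorcinol | Oc1cccc(O)c1Br | starting material
4 | 2-bromo-1,3-bis(4-methylbenzyloxy)benzene | Cc1ccc(COc2cccc(OCc3ccc(C)cc3)c2Br)cc1 | intermediate
5 | 2-[4-bromo-3,5-bis(4-methylbenzyloxy)phenyl]-4,4,5,5-tetramethyl-1,3,2-dioxaborolane | Cc1ccc(COc2cc(B3OC(C)(C)C(C)(C)O3)cc(OCc3ccc(C)cc3)c2Br)cc1 | intermediate (not isolated)
6 | 4-bromo-3,5-bis(4-methylbenzyloxy)phenol | Cc1ccc(COc2cc(O)cc(OCc3ccc(C)cc3)c2Br)cc1 | intermediate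
7 | [4-bromo-3,5-bis(4-methylbenzyloxy)phenoxy]triisopropylsilane | Cc1ccc(COc2cc(O[Si](C(C)C)(C(C)C)C(C)C)cc(OCc3ccc(C)cc3)c2Br)cc1 | intermediate
8 | [2,6-bis(4-methylbenzyloxy)-4-(triisopropylsilyloxy)phenyl]lithium | [Li]c1c(OCc2ccc(C)cc2)cc(O[Si](C(C)C)(C(C)C)C(C)C)cc1OCc1ccc(C)cc1 | intermediate (not isolated)
9 | [2,6-bis(4-methylbenzyloxy)-4-(triisopropylsilyloxy)phenyl]cerium dichloride | Cl[Ce](Cl)c1c(OCc2ccc(C)cc2)cc(O[Si](C(C)C)(C(C)C)C(C)C)cc1OCc1ccc(C)cc1 | intermediate (not isolated)
10 | (2S)-7-benzyloxy-2-(4-benzyloxyphenyl)-4-[2,6-bis(4-methylbenzyloxy)-4-(triisopropylsilyloxy)phenyl]chroman-4-ol, C4 epimers | c1ccccc1COc1ccc([C@@H]2CC(O)(c3c(OCc4ccc(C)cc4)cc(O[Si](C(C)C)(C(C)C)C(C)C)cc3OCc3ccc(C)cc3)c3ccc(OCc4ccccc4)cc3O2)cc1 | intermediate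
11 | (2S,4S)-7-benzyloxy-2-(4-benzyloxyphenyl)-4-[2,6-bis(4-methylbenzyloxy)-4-(triisopropylsilyloxy)phenyl]chromane | c1ccccc1COc1ccc([C@@H]2C[C@H](c3c(OCc4ccc(C)cc4)cc(O[Si](C(C)C)(C(C)C)C(C)C)cc3OCc3ccc(C)cc3)c3ccc(OCc4ccccc4)cc3O2)cc1 | intermediate
12 | 4-[(2S,4S)-7-benzyloxy-2-(4-benzyloxyphenyl)chroman-4-yl]-3,5-bis(4-methylbenzyloxy)phenol | c1ccccc1COc1ccc([C@@H]2C[C@H](c3c(OCc4ccc(C)cc4)cc(O)cc3OCc3ccc(C)cc3)c3ccc(OCc4ccccc4)cc3O2)cc1 | intermediate
13 | 4-hydroxybenzaldehyde | O=Cc1ccc(O)cc1 | starting material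
14 | 4-formylphenyl pivalate | O=Cc1ccc(OC(=O)C(C)(C)C)cc1 | intermediate
15 | rac-4-(1-hydroxyprop-2-en-1-yl)phenyl pivalate | C=CC(O)c1ccc(OC(=O)C(C)(C)C)cc1 | intermediate
16 | 4-[(S)-hydroxy[(2R)-oxiran-2-yl]methyl]phenyl pivalate (erythro) | O[C@@H](c1ccc(OC(=O)C(C)(C)C)cc1)[C@H]1CO1 | intermediate
17 | 4-[(R)-{4-[(2S,4S)-7-benzyloxy-2-(4-benzyloxyphenyl)chroman-4-yl]-3,5-bis(4-methylbenzyloxy)phenoxy}[(2R)-oxiran-2-yl]methyl]phenyl pivalate (threo) | c1ccccc1COc1ccc([C@@H]2C[C@H](c3c(OCc5ccc(C)cc5)cc(O[C@H](c4ccc(OC(=O)C(C)(C)C)cc4)[C@H]4CO4)cc3OCc3ccc(C)cc3)c3ccc(OCc4ccccc4)cc3O2)cc1 | intermediate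
18 | 4-[(2R,3R)-6-[(2S,4S)-7-benzyloxy-2-(4-benzyloxyphenyl)chroman-4-yl]-3-hydroxy-5,7-bis(4-methylbenzyloxy)chroman-2-yl]phenyl pivalate | c1ccccc1COc1ccc([C@@H]2C[C@H](c3c(OCc5ccc(C)cc5)cc4c(c3OCc3ccc(C)cc3)C[C@@H](O)[C@@H](c3ccc(OC(=O)C(C)(C)C)cc3)O4)c3ccc(OCc4ccccc4)cc3O2)cc1 | intermediate
19 | (2R,3R)-6-[(2S,4S)-7-benzyloxy-2-(4-benzyloxyphenyl)chroman-4-yl]-2-(4-hydroxyphenyl)-5,7-bis(4-methylbenzyloxy)chroman-3-ol | c1ccccc1COc1ccc([C@@H]2C[C@H](c3c(OCc5ccc(C)cc5)cc4c(c3OCc3ccc(C)cc3)C[C@@H](O)[C@@H](c3ccc(O)cc3)O4)c3ccc(OCc4ccccc4)cc3O2)cc1 | intermediate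
20 | (2R,3R)-6-[(2S,4S)-7-hydroxy-2-(4-hydroxyphenyl)chroman-4-yl]-2-(4-hydroxyphenyl)chromane-3,5,7-triol | Oc1ccc([C@@H]2C[C@H](c3c(O)cc4c(c3O)C[C@@H](O)[C@@H](c3ccc(O)cc3)O4)c3ccc(O)cc3O2)cc1 | target

**Step count and risks**

Total step count: 14.
Longest linear sequence: 10 steps (3 → 4 → 6 → 7 → 10 → 11 → 12 → 17 → 18 → 19 → 20).

Steps most likely to fail:

Step 12. The Lewis acid may ionise a benzylic C–O bond (at the ether carbon, or at C2 of ring C) or trigger a 1,2-hydride shift of the activated oxirane to a carbonyl compound before ring D attacks. The fallback sets out from 17 and comes back at 18. It replaces the epoxide electrophile by a primary halide. Li2NiBr4 in THF at 0 °C should open the oxirane at CH2 to the bromohydrin F1. Et3SiCl and imidazole give its triethylsilyl ether F2. AgOSO2CF3 with 2,6-di-tert-butylpyridine in CH2Cl2 removes bromide, so that ring D is alkylated at the primary carbon in a 6-exo closure, giving the 3-O-triethylsilyl ether of 18, F3. HF·pyridine in THF then returns 18.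

Step 6. Hydride delivery to the planar C4 cation may show poor facial selectivity and give a mixture of C4 epimers. The fallback sets out from 10 and comes back at 11. Catalytic camphorsulfonic acid with molecular sieves in CH2Cl2 dehydrates 10 to the (2S)-4-aryl-2H-chromene F4. Homogeneous hydrogenation with [Ir(cod)(PCy3)(py)]PF6 and H2 in CH2Cl2 then adds both hydrogens from the face opposite the C2 aryl group, which places the C4 aryl group cis; benzylic ethers survive this catalyst.

Step 5. The basic aryl-metal may enolise the chromanone, with E1cB opening of ring C and loss of material, or add sluggishly because both ortho positions of the nucleophile are substituted. The fallback sets out from 2 and 8 and comes back at 11. It avoids a carbonyl addition altogether. Tf2O with 2,6-di-tert-butyl-4-methylpyridine in CH2Cl2 converts 2 without enolate formation into the (2S)-enol triflate F5. Quenching 8 with B(OiPr)3 and aqueous work-up gives the arylboronic acid F6. Suzuki–Miyaura coupling (Pd(OAc)2, SPhos, K3PO4, toluene/H2O) joins them to the 2H-chromene F4 described above, which is reduced to 11 by the hydrogenation given for step 6.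

**Further compounds**

F1 | step 12 | bromohydrin of 17 (oxirane opened at CH2 by bromide) | c1ccccc1COc1ccc([C@@H]2C[C@H](c3c(OCc5ccc(C)cc5)cc(O[C@H](c4ccc(OC(=O)C(C)(C)C)cc4)[C@H](O)CBr)cc3OCc3ccc(C)cc3)c3ccc(OCc4ccccc4)cc3O2)cc1
F2 | step 12 | triethylsilyl ether of F1 | c1ccccc1COc1ccc([C@@H]2C[C@H](c3c(OCc5ccc(C)cc5)cc(O[C@H](c4ccc(OC(=O)C(C)(C)C)cc4)[C@H](O[Si](CC)(CC)CC)CBr)cc3OCc3ccc(C)cc3)c3ccc(OCc4ccccc4)cc3O2)cc1
F3 | step 12 | 3-O-triethylsilyl ether of 18 | c1ccccc1COc1ccc([C@@H]2C[C@H](c3c(OCc5ccc(C)cc5)cc4c(c3OCc3ccc(C)cc3)C[C@@H](O[Si](CC)(CC)CC)[C@@H](c3ccc(OC(=O)C(C)(C)C)cc3)O4)c3ccc(OCc4ccccc4)cc3O2)cc1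
F4 | step 6 | (2S)-7-benzyloxy-2-(4-benzyloxyphenyl)-4-[2,6-bis(4-methylbenzyloxy)-4-(triisopropylsilyloxy)phenyl]-2H-chromene | c1ccccc1COc1ccc([C@@H]2C=C(c3c(OCc4ccc(C)cc4)cc(O[Si](C(C)C)(C(C)C)C(C)C)cc3OCc3ccc(C)cc3)c3ccc(OCc4ccccc4)cc3O2)cc1
F5 | step 5 | (2S)-7-benzyloxy-2-(4-benzyloxyphenyl)-2H-chromen-4-yl trifluoromethanesulfonate | c1ccccc1COc1ccc([C@@H]2C=C(OS(=O)(=O)C(F)(F)F)c3ccc(OCc4ccccc4)cc3O2)cc1
F6 | step 5 | [2,6-bis(4-methylbenzyloxy)-4-(triisopropylsilyloxy)phenyl]boronic acid | OB(O)c1c(OCc2ccc(C)cc2)cc(O[Si](C(C)C)(C(C)C)C(C)C)cc1OCc1ccc(C)cc1
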